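## Structural features

The target is a daucane ester: a cyclopentane (C1–C5) fused across the C1–C5 bond to a cyclohept-7-en-9-one (C5, C6, C7, C8, C9, C10, C1), with a trans ring fusion (C1 methyl β, C5 hydrogen α). Four stereocentres are clustered: C4 (tertiary carbinol carbon carrying isopropyl and the 4-hydroxybenzoate), C5, C6 (secondary allylic carbinol) and the quaternary C1 on the other side of C5; with daucane locants they are 1R,4R,5S,6S. The fragile groups are the γ-hydroxy enone (elimination under base), the hindered tertiary ester, which sits 1,3 to the free C6 hydroxyl and can migrate to it, and the free phenol. The real difficulties are the all-carbon quaternary centre next to a trans ring fusion, the acylation of a tertiary alcohol flanked by an isopropyl group, and the C8 methyl group on the enone. The key step uses the position of the methyl-bearing C8 between the carbonyl C9 and C7. Without C8 the large ring is a cyclohexanone (C9, C7, C6, C5, C1, C10) whose enol double bond C9=C7 can take up one carbon as a carbene. That ketone is part of a rigid trans-hydrindane in which all four stereocentres can be set before the ring is enlarged.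

## Logic of the disconnections

27 ⇒ 26. Only the two O–Si bonds (phenol and C6–O) are cut. Both hydroxyls are masked as silyl ethers so that one fluoride step ends the synthesis. The forward step must stay close to neutral, because the C4 ester can migrate to O6.

26 ⇒ 24 + 25. The C8–CH3 bond is cut. The ring enlargement delivers C8 as an sp2 bromide, so the methyl group can enter by cross-coupling. The coupling must be neutral and tolerate the ester and both silyl ethers.

24 ⇒ 21 + 22 (through 23). The bonds C9–C8 and C8–C7 are cut and C8 is removed as a carbene. This contracts the seven-membered ring to the six-membered enol ether of a trans-hydrindanone and removes no stereocentre. It demands an enol ether with the double bond towards C7 only, and one that survives the base that makes the carbene.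

21 ⇒ 20. The enol O–Si bond is cut. The forward step needs kinetic deprotonation at C7, not C10, and immediate silylation so that the β-silyloxy group at C6 is not expelled.

20 ⇒ 19. The C6 O–Si bond is cut; the β-hydroxy ketone is protected before any strong base is used.

19 ⇒ 18. The C7–C6 bond is cut (aldol retron). This opens the six-membered ring to a cyclopentane carrying a formyl group (C6) and an acetonyl group (C10–C9–C7) trans to each other. The forward aldol must use the methyl ketone enolate, leave C5 untouched and place the C6 oxygen equatorial.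

18 ⇒ 17 ⇒ 16. Two unmaskings: the C6 aldehyde from a dimethyl acetal and the C9 ketone from a 1,1-disubstituted alkene. Both carbonyls must stay hidden while an organometallic reagent adds at C4, and they must be released in an order that never exposes an aldehyde to ozone.

16 ⇒ 9 + 14 + 13. The C4–isopropyl bond and the O4–acyl bond are cut. The tertiary ester is made from the alkoxide at the moment it forms, which avoids a late esterification of a hindered tertiary alcohol. The addition must come anti to the C5 substituent.

13 ⇒ 12 ⇒ 10. The acyl chloride comes from the acid, and the O–Si bond of the phenol is cut; the silyl group is chosen to survive base.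

9 ⇒ 7 + 8. The C5–C6 bond is cut. The enol ether 7 has its double bond fixed at C4=C5, so the one-carbon unit goes to C5 only. C6 must end up cis to the C1 methyl (anti to the larger group on C1).

7 ⇒ 4 + 5. The C1–CH3 bond is cut. A catalytic asymmetric conjugate addition sets the only catalyst-controlled stereocentre, and trapping the enolate keeps the regiochemistry for the next step.

4 ⇒ 1 + 2. The C1–C10 bond is cut; a 1,2-addition to a vinylogous ester with carbonyl transposition gives the 3-substituted enone.

## Other disconnections considered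

Alternative 1: The cut is at C5–C1 and C5–C6; C5 is taken out as a carbene carbon and the seven-membered ring is traced back to a benzene ring. In the forward step Rh2(OAc)4 decomposes the diazoketone A2, the rhodium carbenoid adds to the ipso/ortho bond of the arene, the norcaradiene opens in a six-electron electrocyclic step, and Et3N moves the double bonds into conjugation to give the azulenone A1.
- In its favour: the whole hydroazulene skeleton, with the C8 methyl and the C9 oxygen in place, arises in one step from a simple arene. On speed of access to the bicyclic carbon framework it is better than the chosen plan.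
- Against it here: A1 is flat and achiral. The quaternary C1 would need an enantioselective conjugate methyl addition to a fully substituted carbon of a trienone, followed by control of the trans fusion, C6 oxygenation and the C4 carbinol. The carbenoid must also choose between two ortho positions.
- Comparison: on mechanism the two plans are equal in kind, since both enlarge a six-membered ring through a cyclopropane that opens electrocyclically. Structurally the chosen plan enlarges last, on a trans-hydrindane that already holds all four stereocentres. In step count the alternative leads up to A1 and is expected to lose that lead afterwards.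

Alternative 2: The cut is at C7–C8 and C5–C1, giving a three-carbon oxyallyl unit (C5–C6–C7) and the four ring carbons of a furan (C8, C9, C10, C1). In the forward step zinc–copper couple reduces the tetrabromoketone A5 to an oxyallyl cation, which adds across the 2- and 5-positions of the furan A4 in a (4+3) cycloaddition; the remaining bromides are removed in the same flask to give the meso ketone A3.
- In its favour: the seven-membered ring, both methyl-bearing carbons and the C6 carbonyl come in one step from two cheap achiral compounds. On direct construction of the seven-membered ring it is better than the chosen plan. Because A3 is meso, one desymmetrising step could set the absolute configuration, so on the source of chirality it is the equal of the chosen plan.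
- Against it here: the bridging oxygen sits on C1 and C8. C1 must become an all-carbon quaternary centre, which means replacing a tertiary ether oxygen by carbon with stereocontrol. The C9=C10 alkene must become the C9 ketone regioselectively, and the whole cyclopentane with the C4 carbinol must still be annulated across C1–C5.
- Comparison: a concerted cycloaddition sets two bonds at once, whereas the chosen plan builds the ring stepwise. The intermediates of the chosen plan carry the right substituents at C1, C4 and C5, so it is expected to be shorter overall.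

Alternative 3: The cut is at C5–C1. In the forward step Rh2(OAc)4 turns the diazo ketoester A7 into a carbenoid at C5, which inserts into the tertiary C–H bond of the stereocentre inherited from (S)-citronellal A8 and closes the cyclopentanone A6 with retention.
- In its favour: the quaternary C1 comes from the chiral pool and its configuration is fixed by retention, with no asymmetric catalyst. On reliability of the absolute configuration at C1 it is better than the chosen plan. A6 carries the C4 ketone, C6 (as ester) and C10–C9 (as protected aldehyde); the way the C5 substituent is placed anti to the larger group on C1 is the same as in the chosen plan, so on that point the two are equal.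
- Against it here: A7 needs several steps from A8 (acetal formation, cleavage of the alkene, chain extension to the β-keto ester, diazo transfer). The 1,3-dicarbonyl unit must be taken apart before isopropyl can be added at C4, and C7, C8 and the seven-membered ring closure remain.
- Comparison: the chosen plan reaches a comparable cyclopentane in three steps and then needs one ring closure and a one-carbon insertion. The alternative is longer both before and after its key step.

Key step: step 12

## Remarks before the route

- Locants C1–C10 are the daucane locants of 27 and are kept for every intermediate; β is the face of the C1 methyl group.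
- Assumption: the copper-catalysed methyl addition of step 2 can be steered to either enantiomer by the choice of ligand enantiomer; the one that gives (R)-7 is used.
- Design of the key-step precursor 21:
  - The enol ether is a triethylsilyl ether, because a trimethylsilyl enol ether is more easily cleaved by tert-butoxide.
  - The C4 oxygen already carries the aroyl group (phenol as triisopropylsilyl ether), so no exchange at the hindered tertiary oxygen is needed after the ring enlargement.
  - The four stereocentres of 21 and 24 were checked and have the configuration of 27.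
- Carbon-delivering reagents are numbered; reagents that deliver only heteroatom groups are listed with SMILES in the steps.

## Route

Step 1
Reactants: 1 3-ethoxycyclopent-2-en-1-one; 2 (2-methylprop-2-en-1-yl)magnesium chloride
Product: 4 3-(2-methylprop-2-en-1-yl)cyclopent-2-en-1-one, via chloromagnesium allylic alkoxide 3 (not isolated)
Conditions: THF, 0 °C; then 1 M HCl, 0 °C, short contact
Reagents that add atoms: (2-methylprop-2-en-1-yl)magnesium chloride (2), CC(=C)C[Mg]Cl; water, O
Why: Stork–Danheiser sequence: the allylic Grignard reagent adds 1,2 to the vinylogous ester and cold dilute acid converts the tertiary allylic alcohol into the transposed 3-substituted enone; the short acid contact should keep the skipped alkene out of conjugation.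

Step 2
Reactants: 4 3-(2-methylprop-2-en-1-yl)cyclopent-2-en-1-one; 5 trimethylaluminium
Product: 7 (R)-triethyl{[3-methyl-3-(2-methylprop-2-en-1-yl)cyclopent-1-en-1-yl]oxy}silane, via dimethylaluminium enolate 6 (not isolated)
Conditions: Me3Al, Cu(OTf)2 (3 mol %), chiral BINOL-based phosphoramidite ligand (6 mol %), Et2O, −30 °C; then Et3SiOTf, THF, −30 → 0 °C
Reagents that add atoms: trimethylaluminium (5), C[Al](C)C; triethylsilyl trifluoromethanesulfonate, CC[Si](CC)(CC)OS(=O)(=O)C(F)(F)F
Why: Copper-catalysed asymmetric conjugate addition of a trialkylaluminium to a 3-substituted cyclopentenone builds the quaternary C1, with the ligand enantiomer chosen so that methyl enters the face giving the R centre; silylation of the aluminium enolate fixes the enol ether at C4=C5 for step 3.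

Step 3
Reactants: 7 (R)-triethyl{[3-methyl-3-(2-methylprop-2-en-1-yl)cyclopent-1-en-1-yl]oxy}silane; 8 trimethyl orthoformate
Product: 9 (2S,3R)-2-(dimethoxymethyl)-3-methyl-3-(2-methylprop-2-en-1-yl)cyclopentan-1-one (acetal carbon cis to the C1 methyl)
Conditions: HC(OMe)3, Me3SiOTf (5 mol %), CH2Cl2, −78 °C; pyridine quench
Reagents that add atoms: trimethyl orthoformate (8), COC(OC)OC
Why: Mukaiyama-type addition of the silyl enol ether to the dimethoxycarbenium ion puts the one-carbon unit C6 on C5 only; approach anti to the larger 2-methylallyl group and the thermodynamic preference of the epimerisable β-keto acetal should both place C6 cis to the C1 methyl.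

Step 4
Reactants: 10 4-hydroxybenzoic acid
Product: 12 4-[(triisopropylsilyl)oxy]benzoic acid, via bis-silylated acid 11 (not isolated)
Conditions: i-Pr3SiCl, imidazole, DMF, 23 °C; then AcOH/THF/H2O, 23 °C
Reagents that add atoms: chlorotriisopropylsilane, CC(C)[Si](Cl)(C(C)C)C(C)C
Why: Imidazole-mediated silylation covers phenol and acid, and the labile silyl ester is solvolysed selectively; the bulky triisopropylsilyl ether is chosen because it should survive the amide bases and tert-butoxide used later.

Step 5
Reactants: 12 4-[(triisopropylsilyl)oxy]benzoic acid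
Product: 13 4-[(triisopropylsilyl)oxy]benzoyl chloride
Conditions: (COCl)2, DMF (cat.), CH2Cl2, 0 → 23 °C
Reagents that add atoms: oxalyl chloride, ClC(=O)C(=O)Cl
Why: Acid chloride formation through the Vilsmeier-type chloroiminium species is fast and leaves the aryl silyl ether intact; the chloride is used crude.

Step 6
Reactants: 9 (2S,3R)-2-(dimethoxymethyl)-3-methyl-3-(2-methylprop-2-en-1-yl)cyclopentan-1-one; 14 isopropyllithium; 13 4-[(triisopropylsilyl)oxy]benzoyl chloride
Product: 16 (1R,2R,3R)-2-(dimethoxymethyl)-3-methyl-3-(2-methylprop-2-en-1-yl)-1-(propan-2-yl)cyclopentyl 4-[(triisopropylsilyl)oxy]benzoate, via dichlorocerium tertiary alkoxide 15 (not isolated)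
Conditions: i-PrLi, CeCl3, THF, −78 °C; then 13, DMAP (cat.), −78 → 23 °C
Reagents that add atoms: isopropyllithium (14), CC(C)[Li]; 4-[(triisopropylsilyl)oxy]benzoyl chloride (13), ClC(=O)c1ccc(O[Si](C(C)C)(C(C)C)C(C)C)cc1
Why: The weakly basic organocerium reagent should add 1,2 to the hindered, enolisable ketone, approaching C4 anti to the neighbouring C5 acetal so that the oxygen is β (cis to C6 and to the C1 methyl); acylating the alkoxide in the same flask installs the tertiary ester without a separate esterification of a hindered alcohol.

Step 7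
Reactants: 16 (1R,2R,3R)-2-(dimethoxymethyl)-3-methyl-3-(2-methylprop-2-en-1-yl)-1-(propan-2-yl)cyclopentyl 4-[(triisopropylsilyl)oxy]benzoate
Product: 17 (1R,2R,3R)-2-(dimethoxymethyl)-3-methyl-3-(2-oxopropyl)-1-(propan-2-yl)cyclopentyl 4-[(triisopropylsilyl)oxy]benzoate
Conditions: O3, CH2Cl2/MeOH, −78 °C; Me2S, −78 → 23 °C
Reagents that add atoms: ozone, [O-][O+]=O
Why: Ozonolysis cleaves the electron-rich 1,1-disubstituted alkene to the methyl ketone (C9); the acetal, the ester and the ester-deactivated arene should not react at −78 °C.

Step 8
Reactants: 17 (1R,2R,3R)-2-(dimethoxymethyl)-3-methyl-3-(2-oxopropyl)-1-(propan-2-yl)cyclopentyl 4-[(triisopropylsilyl)oxy]benzoate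
Product: 18 (1R,2R,3R)-2-formyl-3-methyl-3-(2-oxopropyl)-1-(propan-2-yl)cyclopentyl 4-[(triisopropylsilyl)oxy]benzoate
Conditions: 1 M HCl, THF, 0 → 23 °C
Reagents that add atoms: water, O
Why: Acid-catalysed acetal hydrolysis frees the C6 aldehyde; C5 lies between two fully substituted carbons, so acid-catalysed enolisation and loss of configuration should be slow.

Step 9
Reactants: 18 (1R,2R,3R)-2-formyl-3-methyl-3-(2-oxopropyl)-1-(propan-2-yl)cyclopentyl 4-[(triisopropylsilyl)oxy]benzoate
Product: 19 (1R,3aR,7S,7aS)-7-hydroxy-3a-methyl-5-oxo-1-(propan-2-yl)octahydro-1H-inden-1-yl 4-[(triisopropylsilyl)oxy]benzoate (trans-fused, C6 hydroxyl α and equatorial)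
Conditions: LiN(SiMe3)2, THF, −78 °C; sat. NH4Cl, −78 °C
Reagents that add atoms: none
Why: Kinetic deprotonation of the methyl ketone at C7 and intramolecular aldol addition (6-enolendo-exo-trig) close the six-membered ring, trans-fused because C6 and C10 are trans on the cyclopentane; the C6 oxygen should come out equatorial, since an axial oxygen would clash 1,3-diaxially with the C1 methyl in the chair transition state and in the product.

Step 10
Reactants: 19 (1R,3aR,7S,7aS)-7-hydroxy-3a-methyl-5-oxo-1-(propan-2-yl)octahydro-1H-inden-1-yl 4-[(triisopropylsilyl)oxy]benzoate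
Product: 20 (1R,3aR,7S,7aS)-7-[(tert-butyldimethylsilyl)oxy]-3a-methyl-5-oxo-1-(propan-2-yl)octahydro-1H-inden-1-yl 4-[(triisopropylsilyl)oxy]benzoate
Conditions: t-BuMe2SiOTf, 2,6-lutidine, CH2Cl2, −78 → 0 °C
Reagents that add atoms: tert-butyldimethylsilyl trifluoromethanesulfonate, CC(C)(C)[Si](C)(C)OS(=O)(=O)C(F)(F)F
Why: The silyl triflate silylates the hindered secondary alcohol at low temperature with a base too weak to cause retro-aldol cleavage or dehydration of the β-hydroxy ketone.

Step 11
Reactants: 20 (1R,3aR,7S,7aS)-7-[(tert-butyldimethylsilyl)oxy]-3a-methyl-5-oxo-1-(propan-2-yl)octahydro-1H-inden-1-yl 4-[(triisopropylsilyl)oxy]benzoate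
Product: 21 (1R,3aR,7S,7aS)-7-[(tert-butyldimethylsilyl)oxy]-3a-methyl-1-(propan-2-yl)-5-[(triethylsilyl)oxy]-2,3,3a,4,7,7a-hexahydro-1H-inden-1-yl 4-[(triisopropylsilyl)oxy]benzoate (enol double bond C9=C7)
Conditions: LiN(i-Pr)2, Et3SiCl, THF, −78 °C (ketone added last)
Reagents that add atoms: chlorotriethylsilane, CC[Si](Cl)(CC)CC
Why: Kinetic enolisation should take the C7 proton, because C10 is neopentyl next to the quaternary C1 and C7 is acidified by the β-oxygen; the chlorosilane present from the start silylates the enolate before it can expel the C6 silyloxy group.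

Step 12
Reactants: 21 (1R,3aR,7S,7aS)-7-[(tert-butyldimethylsilyl)oxy]-3a-methyl-1-(propan-2-yl)-5-[(triethylsilyl)oxy]-2,3,3a,4,7,7a-hexahydro-1H-inden-1-yl 4-[(triisopropylsilyl)oxy]benzoate; 22 bromoform
Product: 24 (1R,3aR,8R,8aS)-6-bromo-8-[(tert-butyldimethylsilyl)oxy]-3a-methyl-5-oxo-1-(propan-2-yl)-1,2,3,3a,4,5,8,8a-octahydroazulen-1-yl 4-[(triisopropylsilyl)oxy]benzoate, via siloxydibromocyclopropane 23 (not isolated)
Conditions: CHBr3, KOt-Bu, pentane, −20 → 0 °C; then toluene, 60 °C
Reagents that add atoms: bromoform (22), BrC(Br)Br
Why: tert-Butoxide deprotonates bromoform and α-elimination gives singlet dibromocarbene, which adds as an electrophile in a concerted cheletropic (2+1) step to the only electron-rich alkene, the C9=C7 enol ether, forming C9–C8 and C8–C7 in 23. The closest known reaction type is the addition of dihalocarbenes to cyclic silyl enol ethers with ring opening to 2-halocycloalk-2-enones. The three-membered ring is closed by this cycloaddition; the seven-membered ring is not closed by a new bond but arises when the shared C9–C7 bond breaks in a thermal disrotatory two-electron electrocyclic opening, in which the bromide syn to the six-membered ring leaves and the ring carbons turn inward. The silyloxy group on C9 drives this ionisation, bromide removes the silyl group from the oxocarbenium ion, and C8 is left as the α-bromo carbon of the enone. No stereocentre of 24 is made here: the two cyclopropane centres of 23 (carbene approach anti to the axial C1 methyl is expected) disappear again, and C1, C4, C5 and C6 are not touched. The step needs chemoselectivity for the enol ether over the arene and the ester, which the donor strength of the silyl enol ether secures, and a defined position of the inserted carbon, which is fixed by the enol ether regiochemistry from step 11. The triethylsilyl group should keep the enol ether intact towards tert-butoxide at low temperature, and the C6 silyl ether ends up γ to the ketone, where it cannot leave by β-elimination.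

Step 13
Reactants: 24 (1R,3aR,8R,8aS)-6-bromo-8-[(tert-butyldimethylsilyl)oxy]-3a-methyl-5-oxo-1-(propan-2-yl)-1,2,3,3a,4,5,8,8a-octahydroazulen-1-yl 4-[(triisopropylsilyl)oxy]benzoate; 25 tetramethylstannane
Product: 26 (1R,3aR,8S,8aS)-8-[(tert-butyldimethylsilyl)oxy]-3a,6-dimethyl-5-oxo-1-(propan-2-yl)-1,2,3,3a,4,5,8,8a-octahydroazulen-1-yl 4-[(triisopropylsilyl)oxy]benzoate
Conditions: Me4Sn, Pd(PPh3)4 (5 mol %), CuI (10 mol %), DMF, 80 °C, sealed tube
Reagents that add atoms: tetramethylstannane (25), C[Sn](C)(C)C
Why: Stille coupling: zerovalent palladium inserts into the C8–Br bond of the α-bromo enone, methyl is transferred from tin and reductive elimination gives the 8-methyl enone; the neutral conditions should leave the ester and both silyl ethers alone.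

Step 14
Reactants: 26 (1R,3aR,8S,8aS)-8-[(tert-butyldimethylsilyl)oxy]-3a,6-dimethyl-5-oxo-1-(propan-2-yl)-1,2,3,3a,4,5,8,8a-octahydroazulen-1-yl 4-[(triisopropylsilyl)oxy]benzoate
Product: 27 (1R,3aR,8S,8aS)-8-hydroxy-3a,6-dimethyl-5-oxo-1-(propan-2-yl)-1,2,3,3a,4,5,8,8a-octahydroazulen-1-yl 4-hydroxybenzoate (CNP0153637.1)
Conditions: Bu4NF, AcOH (1:1), THF, 0 → 40 °C
Reagents that add atoms: none
Why: Fluoride cleaves the aryl and the secondary silyl ether in one operation; buffering with acetic acid keeps phenoxide and alkoxide concentrations low, so that the C4 ester should not migrate to O6 and the γ-hydroxy enone should not eliminate.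

## Compound list

1 | 3-ethoxycyclopent-2-en-1-one | CCOC1=CC(=O)CC1 | starting material
2 | (2-methylprop-2-en-1-yl)magnesium chloride | CC(=C)C[Mg]Cl | starting material
3 | chloromagnesium 3-ethoxy-1-(2-methylprop-2-en-1-yl)cyclopent-2-en-1-olate (racemic) | CCOC1=CC(O[Mg]Cl)(CC(C)=C)CC1 | intermediate (not isolated)
4 | 3-(2-methylprop-2-en-1-yl)cyclopent-2-en-1-one | CC(=C)CC1=CC(=O)CC1 | intermediate
5 | trimethylaluminium | C[Al](C)C | starting material
6 | dimethylaluminium (R)-3-methyl-3-(2-methylprop-2-en-1-yl)cyclopent-1-en-1-olate | C[Al](C)OC1=C[C@](C)(CC1)CC(C)=C | intermediate (not isolated)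
7 | (R)-triethyl{[3-methyl-3-(2-methylprop-2-en-1-yl)cyclopent-1-en-1-yl]oxy}silane | CC[Si](CC)(CC)OC1=C[C@](C)(CC1)CC(C)=C | intermediate
8 | trimethyl orthoformate | COC(OC)OC | starting material
9 | (2S,3R)-2-(dimethoxymethyl)-3-methyl-3-(2-methylprop-2-en-1-yl)cyclopentan-1-one | COC(OC)[C@@H]1[C@](C)(CCC1=O)CC(C)=C | intermediate
10 | 4-hydroxybenzoic acid | OC(=O)c1ccc(O)cc1 | starting material
11 | triisopropylsilyl 4-[(triisopropylsilyl)oxy]benzoate | CC(C)[Si](OC(=O)c1ccc(O[Si](C(C)C)(C(C)C)C(C)C)cc1)(C(C)C)C(C)C | intermediate (not isolated)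
12 | 4-[(triisopropylsilyl)oxy]benzoic acid | OC(=O)c1ccc(O[Si](C(C)C)(C(C)C)C(C)C)cc1 | intermediate
13 | 4-[(triisopropylsilyl)oxy]benzoyl chloride | ClC(=O)c1ccc(O[Si](C(C)C)(C(C)C)C(C)C)cc1 | intermediate
14 | isopropyllithium | CC(C)[Li] | starting material
15 | dichlorocerium alkoxide of (1R,2R,3R)-2-(dimethoxymethyl)-3-methyl-3-(2-methylprop-2-en-1-yl)-1-(propan-2-yl)cyclopentan-1-ol | COC(OC)[C@@H]1[C@](C)(CC[C@@]1(O[Ce](Cl)Cl)C(C)C)CC(C)=C | intermediate (not isolated)
16 | (1R,2R,3R)-2-(dimethoxymethyl)-3-methyl-3-(2-methylprop-2-en-1-yl)-1-(propan-2-yl)cyclopentyl 4-[(triisopropylsilyl)oxy]benzoate | COC(OC)[C@@H]1[C@](C)(CC[C@@]1(OC(=O)c1ccc(O[Si](C(C)C)(C(C)C)C(C)C)cc1)C(C)C)CC(C)=C | intermediate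
17 | (1R,2R,3R)-2-(dimethoxymethyl)-3-methyl-3-(2-oxopropyl)-1-(propan-2-yl)cyclopentyl 4-[(triisopropylsilyl)oxy]benzoate | COC(OC)[C@@H]1[C@](C)(CC[C@@]1(OC(=O)c1ccc(O[Si](C(C)C)(C(C)C)C(C)C)cc1)C(C)C)CC(C)=O | intermediate
18 | (1R,2R,3R)-2-formyl-3-methyl-3-(2-oxopropyl)-1-(propan-2-yl)cyclopentyl 4-[(triisopropylsilyl)oxy]benzoate | O=C[C@@H]1[C@](C)(CC[C@@]1(OC(=O)c1ccc(O[Si](C(C)C)(C(C)C)C(C)C)cc1)C(C)C)CC(C)=O | intermediate
19 | (1R,3aR,7S,7aS)-7-hydroxy-3a-methyl-5-oxo-1-(propan-2-yl)octahydro-1H-inden-1-yl 4-[(triisopropylsilyl)oxy]benzoate | O=C1C[C@H](O)[C@@H]2[C@](C)(CC[C@@]2(OC(=O)c2ccc(O[Si](C(C)C)(C(C)C)C(C)C)cc2)C(C)C)C1 | intermediate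
20 | (1R,3aR,7S,7aS)-7-[(tert-butyldimethylsilyl)oxy]-3a-methyl-5-oxo-1-(propan-2-yl)octahydro-1H-inden-1-yl 4-[(triisopropylsilyl)oxy]benzoate | O=C1C[C@H](O[Si](C)(C)C(C)(C)C)[C@@H]2[C@](C)(CC[C@@]2(OC(=O)c2ccc(O[Si](C(C)C)(C(C)C)C(C)C)cc2)C(C)C)C1 | intermediate
21 | (1R,3aR,7S,7aS)-7-[(tert-butyldimethylsilyl)oxy]-3a-methyl-1-(propan-2-yl)-5-[(triethylsilyl)oxy]-2,3,3a,4,7,7a-hexahydro-1H-inden-1-yl 4-[(triisopropylsilyl)oxy]benzoate | CC[Si](CC)(CC)OC1=C[C@H](O[Si](C)(C)C(C)(C)C)[C@@H]2[C@](C)(CC[C@@]2(OC(=O)c2ccc(O[Si](C(C)C)(C(C)C)C(C)C)cc2)C(C)C)C1 | intermediate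
22 | bromoform | BrC(Br)Br | starting material
23 | 8,8-dibromocyclopropane adduct of 21 across C9=C7 (CBr2 on the α face, triethylsilyloxy group kept on C9) | BrC1(Br)[C@@H]2[C@H](O[Si](C)(C)C(C)(C)C)[C@@H]3[C@](C)(CC[C@@]3(OC(=O)c4ccc(O[Si](C(C)C)(C(C)C)C(C)C)cc4)C(C)C)C[C@]12O[Si](CC)(CC)CC | intermediate (not isolated)
24 | (1R,3aR,8R,8aS)-6-bromo-8-[(tert-butyldimethylsilyl)oxy]-3a-methyl-5-oxo-1-(propan-2-yl)-1,2,3,3a,4,5,8,8a-octahydroazulen-1-yl 4-[(triisopropylsilyl)oxy]benzoate | BrC1=C[C@H](O[Si](C)(C)C(C)(C)C)[C@@H]2[C@](C)(CC[C@@]2(OC(=O)c2ccc(O[Si](C(C)C)(C(C)C)C(C)C)cc2)C(C)C)CC1=O | intermediate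
25 | tetramethylstannane | C[Sn](C)(C)C | starting material
26 | (1R,3aR,8S,8aS)-8-[(tert-butyldimethylsilyl)oxy]-3a,6-dimethyl-5-oxo-1-(propan-2-yl)-1,2,3,3a,4,5,8,8a-octahydroazulen-1-yl 4-[(triisopropylsilyl)oxy]benzoate | CC1=C[C@H](O[Si](C)(C)C(C)(C)C)[C@@H]2[C@](C)(CC[C@@]2(OC(=O)c2ccc(O[Si](C(C)C)(C(C)C)C(C)C)cc2)C(C)C)CC1=O | intermediate
27 | (1R,3aR,8S,8aS)-8-hydroxy-3a,6-dimethyl-5-oxo-1-(propan-2-yl)-1,2,3,3a,4,5,8,8a-octahydroazulen-1-yl 4-hydroxybenzoate | CC1=C[C@H](O)[C@@H]2[C@](C)(CC[C@@]2(OC(=O)c2ccc(O)cc2)C(C)C)CC1=O | target

## Step count and least certain steps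

Total step count: 14. Longest linear sequence: 12 steps (steps 1–3 and 6–14, from 1 to 27); the acid chloride 13 is made in a two-step side branch (steps 4 and 5).

Step 12 (key step). The most likely failure is desilylation of the enol ether by tert-butoxide before the carbene is captured, or a siloxydibromocyclopropane that opens sluggishly and decomposes on heating, because the allyl cation develops next to the electron-withdrawing C6 oxygen. Fallback: from 21, methylene transfer with CH2I2/Et2Zn should give the siloxycyclopropane F1. One-electron oxidation with FeCl3 in DMF, which cleaves the C9–C7 bond, followed by NaOAc, should give the C8-unsubstituted cycloheptenone F2. Iodination with I2/pyridine should give the 8-iodo enone F3, and coupling with 25 under the conditions of step 13 comes back to the route at 26.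

Step 3. The weak point is facial discrimination at C5 between a methyl and a 2-methylallyl group on C1. A wrong C5 epimer would carry through to C4 in step 6 and would give a cis-fused ring in step 9. Fallback, which sets C5 on a bicyclic alkene instead: from 9 (either C5 epimer), ozonolysis should give the diketone acetal F4, and NaOMe in MeOH should cyclise it with loss of methanol to the ene-dione F5, in which C5 is trigonal. Ketalisation of the saturated C9 carbonyl with ethylene glycol gives the ketal F6. Addition of 14 with CeCl3 anti to the angular methyl and acylation with 13 gives the tertiary allylic ester F7. Hydroboration–oxidation (BH3·THF, then NaBO3) from the face opposite the angular methyl should give the trans-fused 6α-alcohol F8. Silylation gives the silyl ether F9, and mild aqueous acid removes the ketal and comes back to the route at 20.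

Step 9. The aldehyde 18 carries the C4 carboxylate in the β-position, so deprotonation at C5 instead of C7 would lead to elimination of the ester or to epimerisation at C5; dehydration of the aldol product is a further risk.

Step 6. The cerium alkoxide of a tertiary alcohol flanked by isopropyl may be acylated too slowly, and reduction or enolisation of 9 may compete with addition. Fallback: from 9, the addition is worked up to the tertiary alcohol F10; its potassium alkoxide (KN(SiMe3)2, THF) is then acylated with 13, which comes back to the route at 16.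

Step 11. The enolate may lose the C6 silyloxy group by β-elimination before it is silylated, or deprotonation may occur at C10. Fallback without an enolate: from 20, HC(OMe)3/MeOH with pyridinium p-toluenesulfonate gives the dimethyl ketal F11. Me3SiOTf with i-Pr2NEt eliminates methanol to the methyl enol ether F12. Dibromocarbene addition under the conditions of step 12, followed by dilute acid, comes back to the route at 24.

## Further compounds

F1 | step 12 | siloxycyclopropane from 21 (CH2 across C9=C7, α face) | C1[C@@H]2[C@H](O[Si](C)(C)C(C)(C)C)[C@@H]3[C@](C)(CC[C@@]3(OC(=O)c4ccc(O[Si](C(C)C)(C(C)C)C(C)C)cc4)C(C)C)C[C@]12O[Si](CC)(CC)CC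
F2 | step 12 | C8-unsubstituted cycloheptenone (8-H analogue of 24) | O=C1C=C[C@H](O[Si](C)(C)C(C)(C)C)[C@@H]2[C@](C)(CC[C@@]2(OC(=O)c2ccc(O[Si](C(C)C)(C(C)C)C(C)C)cc2)C(C)C)C1
F3 | step 12 | 8-iodo enone (iodo analogue of 24) | O=C1C(I)=C[C@H](O[Si](C)(C)C(C)(C)C)[C@@H]2[C@](C)(CC[C@@]2(OC(=O)c2ccc(O[Si](C(C)C)(C(C)C)C(C)C)cc2)C(C)C)C1
F4 | step 3 | (3R)-2-(dimethoxymethyl)-3-methyl-3-(2-oxopropyl)cyclopentan-1-one (both C2 epimers) | COC(OC)C1[C@](C)(CCC1=O)CC(C)=O
F5 | step 3 | (R)-3a-methyl-2,3,3a,4-tetrahydro-1H-indene-1,5(6H)-dione (C5=C6 ene-dione) | O=C1CC[C@]2(C)CC(=O)CC=C12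
F6 | step 3 | C9 ethylene ketal of F5 | O=C1CC[C@]2(C)CC3(OCCO3)CC=C12
F7 | step 3 | tertiary allylic ester (4β-aroyloxy, 4α-isopropyl, C5=C6, C9 ketal) | CC(C)[C@]1(OC(=O)c3ccc(O[Si](C(C)C)(C(C)C)C(C)C)cc3)CC[C@]2(C)CC3(OCCO3)CC=C12
F8 | step 3 | trans-fused 6α-hydroxy C9 ketal | O1CCOC12C[C@H](O)[C@@H]3[C@](C)(CC[C@@]3(OC(=O)c4ccc(O[Si](C(C)C)(C(C)C)C(C)C)cc4)C(C)C)C2
F9 | step 3 | 6α-tert-butyldimethylsilyl ether of F8 | O1CCOC12C[C@H](O[Si](C)(C)C(C)(C)C)[C@@H]3[C@](C)(CC[C@@]3(OC(=O)c4ccc(O[Si](C(C)C)(C(C)C)C(C)C)cc4)C(C)C)C2
F10 | step 6 | (1R,2R,3R)-2-(dimethoxymethyl)-3-methyl-3-(2-methylprop-2-en-1-yl)-1-(propan-2-yl)cyclopentan-1-ol | COC(OC)[C@@H]1[C@](C)(CC[C@@]1(O)C(C)C)CC(C)=C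
F11 | step 11 | C9 dimethyl ketal of 20 | COC1(OC)C[C@H](O[Si](C)(C)C(C)(C)C)[C@@H]2[C@](C)(CC[C@@]2(OC(=O)c2ccc(O[Si](C(C)C)(C(C)C)C(C)C)cc2)C(C)C)C1
F12 | step 11 | methyl enol ether (C9=C7) corresponding to 21 | COC1=C[C@H](O[Si](C)(C)C(C)(C)C)[C@@H]2[C@](C)(CC[C@@]2(OC(=O)c2ccc(O[Si](C(C)C)(C(C)C)C(C)C)cc2)C(C)C)C1
A1 | alternative 1 | 5-methoxy-6-methyl-3,4-dihydroazulen-1(2H)-one | O=C1CCC2=C1C=CC(C)=C(OC)C2
A2 | alternative 1 | 1-diazo-4-(3-methoxy-4-methylphenyl)butan-2-one | COc1cc(CCC(=O)C=[N+]=[N-])ccc1C
A3 | alternative 2 | (1R,5S)-1,5-dimethyl-8-oxabicyclo[3.2.1]oct-6-en-3-one | C[C@@]12CC(=O)C[C@@](C)(C=C1)O2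
A4 | alternative 2 | 2,5-dimethylfuran | Cc1ccc(C)o1
A5 | alternative 2 | 1,1,3,3-tetrabromopropan-2-one | BrC(Br)C(=O)C(Br)Br
A6 | alternative 3 | methyl 2-(2,2-dimethoxyethyl)-2-methyl-5-oxocyclopentane-1-carboxylate (configuration as in the SMILES) | COC(=O)[C@@H]1[C@](C)(CCC1=O)CC(OC)OC
A7 | alternative 3 | methyl (6S)-2-diazo-8,8-dimethoxy-6-methyl-3-oxooctanoate | COC(=O)C(=[N+]=[N-])C(=O)CC[C@H](C)CC(OC)OC
A8 | alternative 3 | (S)-citronellal | C[C@@H](CCC=C(C)C)CC=O
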